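**Retrosynthetic overview**

1. Numbering: ring A C1 (carbonyl-bearing), C2 (OH), C3 (Br), C4 (CH3), C5 (Br), C6 (OCH3); ring B C1′ (carbonyl-bearing), C2′ (CHO), C3′ (OH), C5′ (OH), C6′ (prenyl). The plan rests on ring A: without its bromines it is a 2-substituted 3-methoxy-5-methylphenol, the pattern a vinylketene/alkoxyalkyne benzannulation gives.
2. Pestalone D ⇐ acid unmasking (dioxane to the C2′ aldehyde, two MOM ethers to the C3′/C5′ phenols) ⇐ bromination of the ring A phenoxide at C3 and C5 ⇐ oxidation of a diaryl carbinol to the ketone.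
3. Ring A ⇐ 3-methylcyclobutenone + a 1-methoxyalkyne carrying ring B on a silylated propargylic carbinol (forms C1–C2, C5–C6 and C2–C3); ring B is made first and ring A is grown onto it last.
4. Methoxyalkyne ⇐ ring B benzaldehyde + lithium methoxyacetylide (from 2-chloro-1,1-dimethoxyethane); cyclobutenone ⇐ propyne + dichloroketene, then zinc dechlorination.
5. Ring B aldehyde ⇐ methyl 3,5-dihydroxybenzoate: symmetric 2,6-dibromination of the bis-MOM benzyl alcohol, two successive bromine–lithium exchanges (prenyl, then formyl), acetalization, oxidation of the benzylic alcohol.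

Key step: step 14

Remark: Ar stands for the 2-(1,3-dioxan-2-yl)-3,5-bis(methoxymethoxy)-6-(3-methylbut-2-enyl)phenyl group; the target has no stereocentre, and the carbinol centre made in step 10 is carried as a racemate until step 16 removes it.

**Route**

Step 1
Reactants: 1 methyl 3,5-dihydroxybenzoate
Product: 2 methyl 3,5-bis(methoxymethoxy)benzoate
Conditions: MOMCl (2.5 equiv), i-Pr2NEt, CH2Cl2, 0 °C to rt
Reagents that add atoms: chloromethyl methyl ether, COCCl
Why: Base-mediated O-alkylation of both phenols with the α-chloro ether (MOM protection, Williamson type) gives ethers that should survive the hydride, organolithium, fluoride and thermal steps.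

Step 2
Reactants: 2 methyl 3,5-bis(methoxymethoxy)benzoate
Product: 3 [3,5-bis(methoxymethoxy)phenyl]methanol
Conditions: LiAlH4, THF, 0 °C
Reagents that add atoms: none
Why: Hydride reduction of the ester gives the primary benzylic alcohol without touching the MOM acetals.

Step 3
Reactants: 3 [3,5-bis(methoxymethoxy)phenyl]methanol
Product: 4 [2,6-dibromo-3,5-bis(methoxymethoxy)phenyl]methanol
Conditions: NBS (2.05 equiv), MeCN, 0 °C to rt
Reagents that add atoms: N-bromosuccinimide, O=C1CCC(=O)N1Br
Why: Electrophilic aromatic bromination should enter twice at C2 and C6, each para to one MOM-oxy group and ortho to the other, in preference to C4, which is ortho to both and has no para activation, so the symmetric dibromide is expected.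

Step 4
Reactants: 4 [2,6-dibromo-3,5-bis(methoxymethoxy)phenyl]methanol
Product: 5 [[2,6-dibromo-3,5-bis(methoxymethoxy)phenyl]methoxy]tri(propan-2-yl)silane
Conditions: TIPSCl, imidazole, DMF, rt
Reagents that add atoms: chlorotri(propan-2-yl)silane, CC(C)[Si](Cl)(C(C)C)C(C)C
Why: Imidazole-mediated silylation removes the acidic proton before the organolithium steps, and the bulky triisopropylsilyl group is chosen to slow O-to-C silyl migration (retro-Brook) in the ortho-lithiated intermediates.

Step 5
Reactants: 5 [[2,6-dibromo-3,5-bis(methoxymethoxy)phenyl]methoxy]tri(propan-2-yl)silane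
Product: 8 [[2-bromo-3,5-bis(methoxymethoxy)-6-(3-methylbut-2-enyl)phenyl]methoxy]tri(propan-2-yl)silane, via aryllithium 6 (not isolated), via arylcopper 7 (not isolated)
Conditions: n-BuLi (1.0 equiv), THF, −78 °C; CuBr·SMe2 (1.0 equiv), −78 to −40 °C; prenyl bromide, −40 to 0 °C
Reagents that add atoms: 1-bromo-3-methylbut-2-ene, CC(C)=CCBr
Why: Bromine–lithium exchange at one of two equivalent C–Br bonds needs only stoichiometry control, and transmetalation to the arylcopper followed by copper-mediated allylic substitution (SN2) at the primary carbon of the allylic bromide should give the linear prenyl arene.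

Step 6
Reactants: 8 [[2-bromo-3,5-bis(methoxymethoxy)-6-(3-methylbut-2-enyl)phenyl]methoxy]tri(propan-2-yl)silane
Product: 10 2,4-bis(methoxymethoxy)-5-(3-methylbut-2-enyl)-6-[[tri(propan-2-yl)silyl]oxymethyl]benzaldehyde, via aryllithium 9 (not isolated)
Conditions: n-BuLi (1.1 equiv), THF, −78 °C; DMF, −78 to 0 °C; H2O
Reagents that add atoms: N,N-dimethylformamide, CN(C)C=O
Why: A second bromine–lithium exchange and trapping of the aryllithium with DMF (Bouveault formylation) should place the formyl carbon at C2′, next to a MOM-oxy group.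

Step 7
Reactants: 10 2,4-bis(methoxymethoxy)-5-(3-methylbut-2-enyl)-6-[[tri(propan-2-yl)silyl]oxymethyl]benzaldehyde
Product: 11 [[2-(1,3-dioxan-2-yl)-3,5-bis(methoxymethoxy)-6-(3-methylbut-2-enyl)phenyl]methoxy]tri(propan-2-yl)silane
Conditions: TMSO(CH2)3OTMS, TMSOTf (5 mol %), CH2Cl2, −78 to −30 °C; pyridine quench
Reagents that add atoms: 1,3-bis(trimethylsilyloxy)propane, C[Si](C)(C)OCCCO[Si](C)(C)C
Why: Noyori acetalization with the bis-silyl ether of the diol under catalytic TMSOTf at low temperature should form the 1,3-dioxane under aprotic conditions that spare the MOM ethers, the silyl ether and the prenyl alkene.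

Step 8
Reactants: 11 [[2-(1,3-dioxan-2-yl)-3,5-bis(methoxymethoxy)-6-(3-methylbut-2-enyl)phenyl]methoxy]tri(propan-2-yl)silane
Product: 12 [2-(1,3-dioxan-2-yl)-3,5-bis(methoxymethoxy)-6-(3-methylbut-2-enyl)phenyl]methanol
Conditions: Bu4NF, THF, 0 °C to rt
Reagents that add atoms: none
Why: Fluoride-induced Si–O cleavage frees the primary benzylic alcohol, while the acetal and the MOM ethers are inert to fluoride.

Step 9
Reactants: 12 [2-(1,3-dioxan-2-yl)-3,5-bis(methoxymethoxy)-6-(3-methylbut-2-enyl)phenyl]methanol
Product: 13 2-(1,3-dioxan-2-yl)-3,5-bis(methoxymethoxy)-6-(3-methylbut-2-enyl)benzaldehyde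
Conditions: MnO2 (activated, excess), CH2Cl2, rt
Reagents that add atoms: none
Why: MnO2 oxidation of the benzylic alcohol stops at the aldehyde under neutral conditions and leaves the acetal-masked second formyl group differentiated.

Step 10
Reactants: 14 2-chloro-1,1-dimethoxyethane; 13 2-(1,3-dioxan-2-yl)-3,5-bis(methoxymethoxy)-6-(3-methylbut-2-enyl)benzaldehyde
Product: 16 1-(Ar)-3-methoxyprop-2-yn-1-ol (racemic), via lithium methoxyacetylide 15 (not isolated)
Conditions: LiNEt2 (3.3 equiv, from n-BuLi and Et2NH), THF, 0 °C; then 13, −78 to −40 °C; pH 7 buffer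
Reagents that add atoms: none
Why: Two successive amide-induced eliminations (methanol, then HCl) and deprotonation convert the chloroacetal into lithium methoxyacetylide, whose 1,2-addition to the aldehyde gives the propargylic alcohol as a racemate, since nothing in the substrate or reagent is chiral and no control is needed.

Step 11
Reactants: 16 1-(Ar)-3-methoxyprop-2-yn-1-ol (racemic)
Product: 17 tert-butyl[[1-(Ar)-3-methoxyprop-2-yn-1-yl]oxy]dimethylsilane (racemic)
Conditions: TBSCl, imidazole, DMAP (cat.), DMF, rt to 40 °C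
Reagents that add atoms: tert-butylchlorodimethylsilane, CC(C)(C)[Si](C)(C)Cl
Why: Silylation under basic conditions protects the carbinol and avoids the acid that would trigger Meyer–Schuster rearrangement of the 3-alkoxypropargylic alcohol.

Step 12
Reactants: 18 propyne; 19 trichloroacetyl chloride
Product: 21 4,4-dichloro-3-methylcyclobut-2-en-1-one, via dichloroketene 20 (not isolated)
Conditions: Zn(Cu) couple, Et2O–DME, 0 °C to rt, excess propyne under a dry-ice condenser
Reagents that add atoms: none
Why: Zinc dehalogenation of the acid chloride generates dichloroketene, which undergoes [2+2] cycloaddition with the terminal alkyne, its carbonyl carbon bonding to the unsubstituted alkyne carbon, to give the 3-methyl-4,4-dichlorocyclobutenone.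

Step 13
Reactants: 21 4,4-dichloro-3-methylcyclobut-2-en-1-one
Product: 22 3-methylcyclobut-2-en-1-one
Conditions: Zn dust, AcOH, TMEDA, EtOH, 0 °C to rt; careful distillation
Reagents that add atoms: none
Why: Zinc reduction of the α,α-dichloro ketone (reductive dehalogenation through zinc enolates) in the amine-buffered medium should give the cyclobutenone without acid-induced ring cleavage.

Step 14
Reactants: 22 3-methylcyclobut-2-en-1-one; 17 tert-butyl[[1-(Ar)-3-methoxyprop-2-yn-1-yl]oxy]dimethylsilane (racemic)
Product: 27 2-[(tert-butyldimethylsilyloxy)(Ar)methyl]-3-methoxy-5-methylphenol (racemic), via vinylketene 23 (not isolated), via vinylcyclobutenone adduct 24 (not isolated), via dienylketene 25 (not isolated), via cyclohexadienone 26 (not isolated)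
Conditions: 22 (2.5 equiv), toluene, 80 °C then 110 °C, sealed tube
Reagents that add atoms: none
Why: Heating opens 22 by four-electron electrocyclic ring opening to vinylketene 23, which adds [2+2] across the electron-rich alkyne of 17 to give the 4-vinylcyclobutenone 24; a second, reversible four-electron opening gives dienylketene 25, and six-electron electrocyclization followed by enolization of dienone 26 gives phenol 27. This is the Danheiser benzannulation of a cyclobutenone with an alkoxyalkyne, a known route to 3-alkoxyphenols. Ring A is closed by the thermal six-electron electrocyclization that forms C2–C3, after the cycloaddition has formed C1–C2 and C5–C6. No lasting stereocentre is created: the sp3 carbon of 24 is lost on ring opening, and the carbinol centre of 17 is untouched and racemic. The step needs regiocontrol in the [2+2] event, which the methoxy group supplies by making the alkyne carbon remote from oxygen the nucleophilic one, so that this carbon (carrying the ring B carbinol) bonds to the ketene carbonyl carbon and ends between the hydroxyl and the methoxyl. It also needs the ketene to choose the alkyne over the prenyl alkene, which the far higher nucleophilicity of the ynol ether should secure, and the methyl ether cannot fragment by retro-ene loss of an alkene at these temperatures.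

Step 15
Reactants: 27 2-[(tert-butyldimethylsilyloxy)(Ar)methyl]-3-methoxy-5-methylphenol (racemic)
Product: 28 2-[hydroxy(Ar)methyl]-3-methoxy-5-methylphenol (racemic)
Conditions: Bu4NF, THF, rt to 50 °C
Reagents that add atoms: none
Why: Fluoride desilylation frees the carbinol, helped if needed by silyl transfer to the neighbouring phenoxide, under basic conditions that avoid ionization of the o-hydroxybenzhydrol.

Step 16
Reactants: 28 2-[hydroxy(Ar)methyl]-3-methoxy-5-methylphenol (racemic)
Product: 29 (Ar)(2-hydroxy-6-methoxy-4-methylphenyl)methanone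
Conditions: MnO2 (activated, excess), CH2Cl2, rt
Reagents that add atoms: none
Why: MnO2 oxidation of the doubly benzylic alcohol should give the o-hydroxybenzophenone under neutral conditions and removes the only stereocentre.

Step 17
Reactants: 29 (Ar)(2-hydroxy-6-methoxy-4-methylphenyl)methanone
Product: 30 (Ar)(3,5-dibromo-2-hydroxy-6-methoxy-4-methylphenyl)methanone
Conditions: NaH (1.05 equiv), THF, 0 °C; NBS (2.05 equiv), −78 to −20 °C; H2O
Reagents that add atoms: N-bromosuccinimide, O=C1CCC(=O)N1Br
Why: Electrophilic aromatic bromination of the phenoxide occurs ortho and para to the oxide at C3 and C5, the only free positions of ring A, and should be far faster than attack on the prenyl alkene or on ring B, whose free position C4′ is deactivated by the para ketone.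

Step 18
Reactants: 30 (Ar)(3,5-dibromo-2-hydroxy-6-methoxy-4-methylphenyl)methanone
Product: 31 pestalone D, 2-(3,5-dibromo-2-hydroxy-6-methoxy-4-methylbenzoyl)-4,6-dihydroxy-3-(3-methylbut-2-enyl)benzaldehyde
Conditions: 3 M aq HCl, THF, 40 °C
Reagents that add atoms: water, O
Why: Acetal hydrolysis in aqueous acid converts the dioxane into the aldehyde and both MOM ethers into the phenols in one operation, at a temperature kept low to avoid acid-induced chroman formation between the prenyl group and the C5′ phenol.

**Compound list**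

1 | methyl 3,5-dihydroxybenzoate | COC(=O)c1cc(O)cc(O)c1 | starting material
2 | methyl 3,5-bis(methoxymethoxy)benzoate | COC(=O)c1cc(OCOC)cc(OCOC)c1 | intermediate
3 | [3,5-bis(methoxymethoxy)phenyl]methanol | OCc1cc(OCOC)cc(OCOC)c1 | intermediate
4 | [2,6-dibromo-3,5-bis(methoxymethoxy)phenyl]methanol | OCc1c(Br)c(OCOC)cc(OCOC)c1Br | intermediate
5 | [[2,6-dibromo-3,5-bis(methoxymethoxy)phenyl]methoxy]tri(propan-2-yl)silane | CC(C)[Si](OCc1c(Br)c(OCOC)cc(OCOC)c1Br)(C(C)C)C(C)C | intermediate
6 | [3-bromo-4,6-bis(methoxymethoxy)-2-[[tri(propan-2-yl)silyl]oxymethyl]phenyl]lithium (formed in the flask) | CC(C)[Si](OCc1c(Br)c(OCOC)cc(OCOC)c1[Li])(C(C)C)C(C)C | intermediate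
7 | [3-bromo-4,6-bis(methoxymethoxy)-2-[[tri(propan-2-yl)silyl]oxymethyl]phenyl]copper (formed in the flask) | CC(C)[Si](OCc1c(Br)c(OCOC)cc(OCOC)c1[Cu])(C(C)C)C(C)C | intermediate
8 | [[2-bromo-3,5-bis(methoxymethoxy)-6-(3-methylbut-2-enyl)phenyl]methoxy]tri(propan-2-yl)silane | CC(C)[Si](OCc1c(Br)c(OCOC)cc(OCOC)c1CC=C(C)C)(C(C)C)C(C)C | intermediate
9 | [2,4-bis(methoxymethoxy)-5-(3-methylbut-2-enyl)-6-[[tri(propan-2-yl)silyl]oxymethyl]phenyl]lithium (formed in the flask) | CC(C)[Si](OCc1c([Li])c(OCOC)cc(OCOC)c1CC=C(C)C)(C(C)C)C(C)C | intermediate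
10 | 2,4-bis(methoxymethoxy)-5-(3-methylbut-2-enyl)-6-[[tri(propan-2-yl)silyl]oxymethyl]benzaldehyde | CC(C)[Si](OCc1c(C=O)c(OCOC)cc(OCOC)c1CC=C(C)C)(C(C)C)C(C)C | intermediate
11 | [[2-(1,3-dioxan-2-yl)-3,5-bis(methoxymethoxy)-6-(3-methylbut-2-enyl)phenyl]methoxy]tri(propan-2-yl)silane | CC(C)[Si](OCc1c(C2OCCCO2)c(OCOC)cc(OCOC)c1CC=C(C)C)(C(C)C)C(C)C | intermediate
12 | [2-(1,3-dioxan-2-yl)-3,5-bis(methoxymethoxy)-6-(3-methylbut-2-enyl)phenyl]methanol | OCc1c(C2OCCCO2)c(OCOC)cc(OCOC)c1CC=C(C)C | intermediate
13 | 2-(1,3-dioxan-2-yl)-3,5-bis(methoxymethoxy)-6-(3-methylbut-2-enyl)benzaldehyde | O=Cc1c(C2OCCCO2)c(OCOC)cc(OCOC)c1CC=C(C)C | intermediate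
14 | 2-chloro-1,1-dimethoxyethane | COC(CCl)OC | starting material
15 | lithium methoxyacetylide (formed in the flask) | [Li]C#COC | intermediate
16 | 1-[2-(1,3-dioxan-2-yl)-3,5-bis(methoxymethoxy)-6-(3-methylbut-2-enyl)phenyl]-3-methoxyprop-2-yn-1-ol (racemic) | COC#CC(O)c1c(C2OCCCO2)c(OCOC)cc(OCOC)c1CC=C(C)C | intermediate
17 | tert-butyl[[1-[2-(1,3-dioxan-2-yl)-3,5-bis(methoxymethoxy)-6-(3-methylbut-2-enyl)phenyl]-3-methoxyprop-2-yn-1-yl]oxy]dimethylsilane (racemic) | COC#CC(O[Si](C)(C)C(C)(C)C)c1c(C2OCCCO2)c(OCOC)cc(OCOC)c1CC=C(C)C | intermediate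
18 | propyne | CC#C | starting material
19 | trichloroacetyl chloride | ClC(=O)C(Cl)(Cl)Cl | starting material
20 | dichloroketene (formed in the flask) | ClC(Cl)=C=O | intermediate
21 | 4,4-dichloro-3-methylcyclobut-2-en-1-one | CC1=CC(=O)C1(Cl)Cl | intermediate
22 | 3-methylcyclobut-2-en-1-one | CC1=CC(=O)C1 | intermediate
23 | 3-methylbuta-1,3-dien-1-one, the vinylketene (formed in the flask) | C=C(C)C=C=O | intermediate
24 | 2-[(tert-butyldimethylsilyloxy)(Ar)methyl]-3-methoxy-4-(prop-1-en-2-yl)cyclobut-2-en-1-one (mixture of diastereomers, formed in the flask) | COC1=C(C(O[Si](C)(C)C(C)(C)C)c2c(C3OCCCO3)c(OCOC)cc(OCOC)c2CC=C(C)C)C(=O)C1C(C)=C | intermediate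
25 | 2-[(tert-butyldimethylsilyloxy)(Ar)methyl]-3-methoxy-5-methylhexa-1,3,5-trien-1-one, the dienylketene with the ketene and isopropenyl groups cis on the C3=C4 bond (racemic, formed in the flask) | CO/C(=C/C(C)=C)C(=C=O)C(O[Si](C)(C)C(C)(C)C)c1c(C2OCCCO2)c(OCOC)cc(OCOC)c1CC=C(C)C | intermediate
26 | 2-[(tert-butyldimethylsilyloxy)(Ar)methyl]-3-methoxy-5-methylcyclohexa-2,4-dien-1-one (racemic, formed in the flask) | COC1=C(C(O[Si](C)(C)C(C)(C)C)c2c(C3OCCCO3)c(OCOC)cc(OCOC)c2CC=C(C)C)C(=O)CC(C)=C1 | intermediate
27 | 2-[(tert-butyldimethylsilyloxy)[2-(1,3-dioxan-2-yl)-3,5-bis(methoxymethoxy)-6-(3-methylbut-2-enyl)phenyl]methyl]-3-methoxy-5-methylphenol (racemic) | COc1cc(C)cc(O)c1C(O[Si](C)(C)C(C)(C)C)c1c(C2OCCCO2)c(OCOC)cc(OCOC)c1CC=C(C)C | intermediate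
28 | 2-[[2-(1,3-dioxan-2-yl)-3,5-bis(methoxymethoxy)-6-(3-methylbut-2-enyl)phenyl](hydroxy)methyl]-3-methoxy-5-methylphenol (racemic) | COc1cc(C)cc(O)c1C(O)c1c(C2OCCCO2)c(OCOC)cc(OCOC)c1CC=C(C)C | intermediate
29 | [2-(1,3-dioxan-2-yl)-3,5-bis(methoxymethoxy)-6-(3-methylbut-2-enyl)phenyl](2-hydroxy-6-methoxy-4-methylphenyl)methanone | COc1cc(C)cc(O)c1C(=O)c1c(C2OCCCO2)c(OCOC)cc(OCOC)c1CC=C(C)C | intermediate
30 | (3,5-dibromo-2-hydroxy-6-methoxy-4-methylphenyl)[2-(1,3-dioxan-2-yl)-3,5-bis(methoxymethoxy)-6-(3-methylbut-2-enyl)phenyl]methanone | COc1c(Br)c(C)c(Br)c(O)c1C(=O)c1c(C2OCCCO2)c(OCOC)cc(OCOC)c1CC=C(C)C | intermediate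
31 | pestalone D, 2-(3,5-dibromo-2-hydroxy-6-methoxy-4-methylbenzoyl)-4,6-dihydroxy-3-(3-methylbut-2-enyl)benzaldehyde | COc1c(Br)c(C)c(Br)c(O)c1C(=O)c1c(C=O)c(O)cc(O)c1CC=C(C)C | target

**Step count and risks**

Total: 18 steps. Longest linear sequence: 16 steps (steps 1 to 11, then 14 to 18); steps 12 and 13 form the short branch to the cyclobutenone.

Steps most likely to fail:

Step 14. The alkyne carbon that must bond to the ketene carries a bulky silyloxy(aryl)methyl group, so the [2+2] capture may be slow. The vinylketene would then be lost to dimerization or to O-acylation of phenol already formed; a brief K2CO3/MeOH treatment would return any such aryl ester to 27. If the annulation itself cannot be made to work, ring A would be brought in as a preformed arene and the carbinol bond made by directed ortho-metalation and aryllithium addition. This fallback sets out from aldehyde 13 and returns at diol 28. Commercial 3-methoxy-5-methylphenol would be alkylated with SEMCl and NaH in DMF to give 1-methoxy-3-methyl-5-[[2-(trimethylsilyl)ethoxy]methoxy]benzene F1. n-BuLi in THF at 0 °C should lithiate the position between the two oxygen substituents to give [2-methoxy-4-methyl-6-[[2-(trimethylsilyl)ethoxy]methoxy]phenyl]lithium F2. Addition of F2 to 13 at −78 °C would give the carbinol (Ar)[2-methoxy-4-methyl-6-[[2-(trimethylsilyl)ethoxy]methoxy]phenyl]methanol F3. Bu4NF in THF/DMPU at 60 °C would then remove the SEM group and deliver 28, from which steps 16 to 18 follow unchanged.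

Step 17. The ketone-conjugated phenoxide may react too slowly, so that the brominating agent attacks the trisubstituted alkene (bromonium ion captured by the neighbouring MOM-ether oxygen) or ring B at C4′, or bromination stops at one bromine. The fallback resequences the end game so that the halogenation acts on the far more nucleophilic, non-acylated phenoxide. It sets out from phenol 27 and returns at dibromo ketone 30. Treatment of 27 with NaH and then NBS (2.05 equiv) in THF at −78 °C would give 2,4-dibromo-6-[(tert-butyldimethylsilyloxy)(Ar)methyl]-5-methoxy-3-methylphenol F4. Bu4NF in THF would give 2,4-dibromo-6-[hydroxy(Ar)methyl]-5-methoxy-3-methylphenol F5. MnO2 in CH2Cl2 would then oxidize F5 to 30.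

Step 16. The carbinol is shielded by four ortho substituents, so oxidation may be sluggish, and the electron-rich free phenol may be oxidized in competition (quinone formation or oxidative coupling). The fallback masks the phenol for the oxidation. It sets out from diol 28 and returns at ketone 29. TBSCl (1.1 equiv) and imidazole in DMF at 0 °C should silylate the phenol selectively, the secondary carbinol being far more hindered, to give [2-(tert-butyldimethylsilyloxy)-6-methoxy-4-methylphenyl](Ar)methanol F6. Dess–Martin periodinane in CH2Cl2 would oxidize F6 to [2-(tert-butyldimethylsilyloxy)-6-methoxy-4-methylphenyl](Ar)methanone F7. Bu4NF in THF at 0 °C would then free the phenol and give 29.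

**Further compounds**

F1 | step 14 | 1-methoxy-3-methyl-5-[[2-(trimethylsilyl)ethoxy]methoxy]benzene | COc1cc(C)cc(OCOCC[Si](C)(C)C)c1
F2 | step 14 | [2-methoxy-4-methyl-6-[[2-(trimethylsilyl)ethoxy]methoxy]phenyl]lithium | [Li]c1c(OC)cc(C)cc1OCOCC[Si](C)(C)C
F3 | step 14 | [2-(1,3-dioxan-2-yl)-3,5-bis(methoxymethoxy)-6-(3-methylbut-2-enyl)phenyl][2-methoxy-4-methyl-6-[[2-(trimethylsilyl)ethoxy]methoxy]phenyl]methanol (racemic) | COc1cc(C)cc(OCOCC[Si](C)(C)C)c1C(O)c1c(C2OCCCO2)c(OCOC)cc(OCOC)c1CC=C(C)C
F4 | step 17 | 2,4-dibromo-6-[(tert-butyldimethylsilyloxy)[2-(1,3-dioxan-2-yl)-3,5-bis(methoxymethoxy)-6-(3-methylbut-2-enyl)phenyl]methyl]-5-methoxy-3-methylphenol (racemic) | COc1c(Br)c(C)c(Br)c(O)c1C(O[Si](C)(C)C(C)(C)C)c1c(C2OCCCO2)c(OCOC)cc(OCOC)c1CC=C(C)C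
F5 | step 17 | 2,4-dibromo-6-[[2-(1,3-dioxan-2-yl)-3,5-bis(methoxymethoxy)-6-(3-methylbut-2-enyl)phenyl](hydroxy)methyl]-5-methoxy-3-methylphenol (racemic) | COc1c(Br)c(C)c(Br)c(O)c1C(O)c1c(C2OCCCO2)c(OCOC)cc(OCOC)c1CC=C(C)C
F6 | step 16 | [2-(tert-butyldimethylsilyloxy)-6-methoxy-4-methylphenyl][2-(1,3-dioxan-2-yl)-3,5-bis(methoxymethoxy)-6-(3-methylbut-2-enyl)phenyl]methanol (racemic) | COc1cc(C)cc(O[Si](C)(C)C(C)(C)C)c1C(O)c1c(C2OCCCO2)c(OCOC)cc(OCOC)c1CC=C(C)C
F7 | step 16 | [2-(tert-butyldimethylsilyloxy)-6-methoxy-4-methylphenyl][2-(1,3-dioxan-2-yl)-3,5-bis(methoxymethoxy)-6-(3-methylbut-2-enyl)phenyl]methanone | COc1cc(C)cc(O[Si](C)(C)C(C)(C)C)c1C(=O)c1c(C2OCCCO2)c(OCOC)cc(OCOC)c1CC=C(C)C
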